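**Retrosynthetic overview**

1. The furan ring closes last: the 2'-OH of a 2-ethoxy-isoflavone adds to C2 and expels ethanol (step 17). The pyranone ring closes before it by SNAr of a β-keto ester enolate oxygen on C8a–F (step 16). The keto ester comes from ring A acid 13 and ring B arylacetate 21 (C3–C4 bond, step 15).
2. Ring A acid 13: the dihydropyran is annulated in one flask onto a benzylic chloride with 2,2-dimethyloxirane (formal [3+3]). This makes the bond from the benzylic CH2 to the oxirane CH2 and the bond from the tertiary oxygen to C5. Prenyl then enters at the last ring C–H.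
3. Enabling feature: in ring A the benzylic carbon on C6 and its ortho neighbour C5 form a nucleophile/electrophile pair once C5 is held as C–F, and this pair matches the electrophilic CH2 and nucleophilic O of the oxirane. The other neighbour, C7, carries an inert protected oxygen. The alternating O (C5, C7, C8a) and C (C4a, C6, C8) pattern of ring A maps onto mirror-symmetric 2,6-difluoro-4-hydroxybenzaldehyde, so no regiochemical choice arises. An acid-mediated prenyl cyclization could not tell O5 from O7 or spare the C8 prenyl group.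
4. Ring B ester 21: 2,5-dihydroxybenzaldehyde → 4-bromo-2,5-bis(MOM-oxy)phenol → aryl propargyl ether → Claisen/oxa-6π chromene → palladium-catalysed α-arylation of an acetate.
5. Order of ring formation: dihydropyran on ring A (step 5), chromene on ring B (step 13), pyranone (step 16), furan (step 17).

Key step: step 5

Remark on the chemistry: locants follow isoflavone usage (O1, C2–C8a for the chromenone; C1'–C6' for ring B). The target has no stereocentre. Keto ester 23 forms as a racemate at an enolizable centre that step 16 removes.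

**Route**

Step 1
Reactants: 1 2,6-difluoro-4-hydroxybenzaldehyde
Product: 2 4-(1,3-dioxolan-2-yl)-3,5-difluorophenol
Conditions: ethylene glycol, p-TsOH·H2O (cat.), toluene, reflux, Dean–Stark trap
Reagents that add atoms: ethylene glycol (OCCO)
Why: Acid-catalysed acetalization with azeotropic removal of water should mask the aldehyde, the future C4 carbonyl carbon, against the organometallic steps.

Step 2
Reactants: 2 4-(1,3-dioxolan-2-yl)-3,5-difluorophenol
Product: 3 2-[2,6-difluoro-4-(methoxymethoxy)phenyl]-1,3-dioxolane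
Conditions: MOMCl, i-Pr2NEt, CH2Cl2, 0 °C → rt
Reagents that add atoms: chloromethyl methyl ether, MOMCl (COCCl)
Why: Williamson-type O-alkylation of the phenol should give the MOM ether, which protects O7 and directs the metalations of steps 3 and 6.

Step 3
Reactants: 3 2-[2,6-difluoro-4-(methoxymethoxy)phenyl]-1,3-dioxolane
Product: 5 [3-(1,3-dioxolan-2-yl)-2,4-difluoro-6-(methoxymethoxy)phenyl]methanol, via aldehyde 4 (not isolated)
Conditions: n-BuLi, THF, −78 °C; DMF, −78 °C; then MeOH, NaBH4, −78 → 0 °C
Reagents that add atoms: N,N-dimethylformamide, DMF (CN(C)C=O)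
Why: Directed ortho-metalation should be unambiguous because the two equivalent ring C–H bonds each lie between OMOM and F; formylation with DMF and borohydride reduction in the same flask then give the benzylic alcohol (the aryllithium is kept at −78 °C so that it does not lose LiF).

Step 4
Reactants: 5 [3-(1,3-dioxolan-2-yl)-2,4-difluoro-6-(methoxymethoxy)phenyl]methanol
Product: 6 2-[3-(chloromethyl)-2,6-difluoro-4-(methoxymethoxy)phenyl]-1,3-dioxolane
Conditions: PPh3, N-chlorosuccinimide, CH2Cl2, 0 °C → rt
Reagents that add atoms: N-chlorosuccinimide (O=C1CCC(=O)N1Cl)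
Why: Appel-type chlorination should convert the benzylic alcohol to the chloride under neutral conditions that spare the acetal and the MOM ether.

Step 5
Reactants: 6 2-[3-(chloromethyl)-2,6-difluoro-4-(methoxymethoxy)phenyl]-1,3-dioxolane, 7 2,2-dimethyloxirane
Product: 10 2-[7-fluoro-5-(methoxymethoxy)-2,2-dimethyl-3,4-dihydro-2H-chromen-8-yl]-1,3-dioxolane, via benzylmagnesium chloride 8 (not isolated), via chloromagnesium alkoxide 9 (not isolated)
Conditions: Mg turnings, 2-MeTHF, 0 °C → rt; CuI (5 mol %), 7, −20 → 0 °C; then KOt-Bu, DMPU, 80 °C (one flask)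
Reagents that add atoms: none
Why: Magnesium inserts into the benzylic C–Cl bond of 6, and the benzyl Grignard reagent 8, under CuI catalysis, opens 2,2-dimethyloxirane by SN2 attack at its unsubstituted CH2 (the CH2–CH2 bond); the tertiary alkoxide 9 set free, once exchanged to its potassium salt, displaces the neighbouring fluoride by addition–elimination through a Meisenheimer complex (the aryl C–O bond). The closest known reactions are the copper-catalysed opening of isobutylene oxide by benzyl Grignard reagents and the base-mediated cyclization of 4-(2-fluorophenyl)-2-methylbutan-2-ols to 2,2-dimethylchromans on fluoroarenes without strong activation (dipolar aprotic solvent, 80–120 °C); here they are run back to back as a formal [3+3] annulation. The one new ring, the dihydropyran, closes by a six-membered intramolecular SNAr (the alkoxide oxygen attacks the ring carbon in a 6-exo sense and fluoride leaves). No stereocentre is formed. Two selectivities are needed: attack at the CH2 and not the quaternary carbon of the oxirane, which sterics and copper catalysis at low temperature should secure (this also outruns magnesium-halide-induced rearrangement to isobutyraldehyde); and displacement of the right fluoride, which is secured because only the fluorine ortho to the benzylic carbon is within reach of the tether, the other ortho position carrying the inert OMOM group and the second fluorine sitting para.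

Step 6
Reactants: 10 2-[7-fluoro-5-(methoxymethoxy)-2,2-dimethyl-3,4-dihydro-2H-chromen-8-yl]-1,3-dioxolane
Product: 11 2-[7-fluoro-5-(methoxymethoxy)-2,2-dimethyl-6-(3-methylbut-2-en-1-yl)-3,4-dihydro-2H-chromen-8-yl]-1,3-dioxolane
Conditions: n-BuLi, THF, −78 °C; CuBr·SMe2 (20 mol %), prenyl bromide, −78 → 0 °C
Reagents that add atoms: prenyl bromide, 1-bromo-3-methylbut-2-ene (CC(C)=CCBr)
Why: Directed ortho-metalation at the only remaining ring C–H (between OMOM and F) followed by copper-catalysed SN2 allylation at the unhindered CH2 terminus of prenyl bromide should install the C8 prenyl group.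

Step 7
Reactants: 11 2-[7-fluoro-5-(methoxymethoxy)-2,2-dimethyl-6-(3-methylbut-2-en-1-yl)-3,4-dihydro-2H-chromen-8-yl]-1,3-dioxolane
Product: 12 7-fluoro-5-(methoxymethoxy)-2,2-dimethyl-6-(3-methylbut-2-en-1-yl)-3,4-dihydro-2H-chromene-8-carbaldehyde
Conditions: PPTS (cat.), acetone/H2O, 50 °C
Reagents that add atoms: water (O)
Why: Mild acid-catalysed acetal hydrolysis should free the aldehyde, since the dioxolane of an electron-rich benzaldehyde is cleaved far faster than an aryl MOM ether.

Step 8
Reactants: 12 7-fluoro-5-(methoxymethoxy)-2,2-dimethyl-6-(3-methylbut-2-en-1-yl)-3,4-dihydro-2H-chromene-8-carbaldehyde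
Product: 13 7-fluoro-5-(methoxymethoxy)-2,2-dimethyl-6-(3-methylbut-2-en-1-yl)-3,4-dihydro-2H-chromene-8-carboxylic acid
Conditions: NaClO2, NaH2PO4, 2-methylbut-2-ene, t-BuOH/H2O, rt
Reagents that add atoms: sodium chlorite, NaClO2 ([Na+].[O-]Cl=O)
Why: Pinnick oxidation should give the acid, with 2-methylbut-2-ene scavenging HOCl so that the prenyl double bond and the fully substituted arene are left alone.

Step 9
Reactants: 14 2,5-dihydroxybenzaldehyde
Product: 15 2,5-bis(methoxymethoxy)benzaldehyde
Conditions: MOMCl, i-Pr2NEt, CH2Cl2, 0 °C → reflux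
Reagents that add atoms: chloromethyl methyl ether, MOMCl (COCCl)
Why: Double Williamson-type O-alkylation should protect both phenols, heating being used for the hydrogen-bonded 2-OH.

Step 10
Reactants: 15 2,5-bis(methoxymethoxy)benzaldehyde
Product: 16 4-bromo-2,5-bis(methoxymethoxy)benzaldehyde
Conditions: N-bromosuccinimide, DMF, rt
Reagents that add atoms: N-bromosuccinimide (O=C1CCC(=O)N1Br)
Why: Electrophilic aromatic bromination should go to C4, ortho to the 5-OMOM group and para to the formyl group, the position known to react in 2,5-dialkoxybenzaldehydes.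

Step 11
Reactants: 16 4-bromo-2,5-bis(methoxymethoxy)benzaldehyde
Product: 18 4-bromo-2,5-bis(methoxymethoxy)phenol, via aryl formate 17 (not isolated)
Conditions: mCPBA, NaHCO3, CH2Cl2, 0 °C → rt; then K2CO3 (cat.), MeOH, rt
Reagents that add atoms: 3-chloroperbenzoic acid, mCPBA (OOC(=O)c1cccc(Cl)c1)
Why: Baeyer–Villiger oxidation with aryl migration should give the aryl formate, and catalytic methanolysis then frees the phenol whose oxygen becomes the ring B pyran oxygen.

Step 12
Reactants: 18 4-bromo-2,5-bis(methoxymethoxy)phenol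
Product: 19 1-bromo-2,5-bis(methoxymethoxy)-4-[(2-methylbut-3-yn-2-yl)oxy]benzene
Conditions: 3-chloro-3-methylbut-1-yne, K2CO3, KI, CuI (cat.), DMF, 60 °C
Reagents that add atoms: 3-chloro-3-methylbut-1-yne (CC(C)(Cl)C#C)
Why: Copper-assisted O-alkylation of the phenoxide with the tertiary propargylic chloride should give the aryl 1,1-dimethylpropargyl ether.

Step 13
Reactants: 19 1-bromo-2,5-bis(methoxymethoxy)-4-[(2-methylbut-3-yn-2-yl)oxy]benzene
Product: 20 6-bromo-5,8-bis(methoxymethoxy)-2,2-dimethyl-2H-chromene
Conditions: N,N-diethylaniline, 180 °C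
Reagents that add atoms: none
Why: Thermal aromatic propargyl Claisen rearrangement to the only free ortho position, followed by enolization, 1,5-hydrogen shift and oxa-6π electrocyclization, should give the 2,2-dimethyl-2H-chromene.

Step 14
Reactants: 20 6-bromo-5,8-bis(methoxymethoxy)-2,2-dimethyl-2H-chromene
Product: 21 ethyl 2-[5,8-bis(methoxymethoxy)-2,2-dimethyl-2H-chromen-6-yl]acetate
Conditions: BrZnCH2CO2Et (commercial 0.5 M solution in THF), Pd2(dba)3 (2.5 mol %), XPhos (10 mol %), THF, 65 °C
Reagents that add atoms: (2-ethoxy-2-oxoethyl)zinc bromide (CCOC(=O)C[Zn]Br)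
Why: Palladium-catalysed α-arylation of an ester (Negishi-type coupling of the Reformatsky reagent with the aryl bromide) should install the acetate arm at C1'.

Step 15
Reactants: 13 7-fluoro-5-(methoxymethoxy)-2,2-dimethyl-6-(3-methylbut-2-en-1-yl)-3,4-dihydro-2H-chromene-8-carboxylic acid, 21 ethyl 2-[5,8-bis(methoxymethoxy)-2,2-dimethyl-2H-chromen-6-yl]acetate
Product: 23 ethyl 2-[5,8-bis(methoxymethoxy)-2,2-dimethyl-2H-chromen-6-yl]-3-[7-fluoro-5-(methoxymethoxy)-2,2-dimethyl-6-(3-methylbut-2-en-1-yl)-3,4-dihydro-2H-chromen-8-yl]-3-oxopropanoate, via acid chloride 22 (not isolated)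
Conditions: 13, 1-chloro-N,N,2-trimethylprop-1-en-1-amine, CH2Cl2, 0 °C → rt; 21, LiN(SiMe3)2 (2.2 equiv), THF, −78 °C; then 22, −78 → 0 °C
Reagents that add atoms: none
Why: Crossed Claisen-type C-acylation of the lithium ester enolate with the acid chloride, made under neutral conditions that spare the prenyl group and the MOM ether, should form the C3–C4 bond, the second equivalent of base taking up the acidic keto ester.

Step 16
Reactants: 23 ethyl 2-[5,8-bis(methoxymethoxy)-2,2-dimethyl-2H-chromen-6-yl]-3-[7-fluoro-5-(methoxymethoxy)-2,2-dimethyl-6-(3-methylbut-2-en-1-yl)-3,4-dihydro-2H-chromen-8-yl]-3-oxopropanoate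
Product: 24 2-ethoxy-7-(methoxymethoxy)-8-(3-methylbut-2-en-1-yl)-3-[5,8-bis(methoxymethoxy)-2,2-dimethyl-2H-chromen-6-yl]-4H-chromen-4-one with a 2,2-dimethyl-3,4-dihydro-2H-pyran fused at C5–C6 (ring oxygen on C5)
Conditions: K2CO3, DMF, 80 °C
Reagents that add atoms: none
Why: Intramolecular SNAr should close the pyranone ring, the ester carbonyl oxygen of the enolate attacking the C–F carbon ortho to the ketone (six-membered closure), as in the known synthesis of 2-alkoxychromones from 2-fluorobenzoyl malonates and keto esters.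

Step 17
Reactants: 24 2-ethoxy-7-(methoxymethoxy)-8-(3-methylbut-2-en-1-yl)-3-[5,8-bis(methoxymethoxy)-2,2-dimethyl-2H-chromen-6-yl]-4H-chromen-4-one with a 2,2-dimethyl-3,4-dihydro-2H-pyran fused at C5–C6 (ring oxygen on C5)
Product: 25 CNP0081330.0
Conditions: HCl (1.25 M in MeOH), MeOH/CH2Cl2, 40 °C
Reagents that add atoms: none
Why: Acidic methanolysis should remove the three MOM ethers, and the freed 2'-OH then adds to C2 of the 2-alkoxychromone and expels ethanol (addition–elimination, five-membered closure), which completes the benzofuran ring and the target.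

**Compound list**

1 | 2,6-difluoro-4-hydroxybenzaldehyde | O=Cc1c(F)cc(O)cc1F | starting material
2 | 4-(1,3-dioxolan-2-yl)-3,5-difluorophenol | Oc1cc(F)c(C2OCCO2)c(F)c1 | intermediate
3 | 2-[2,6-difluoro-4-(methoxymethoxy)phenyl]-1,3-dioxolane | COCOc1cc(F)c(C2OCCO2)c(F)c1 | intermediate
4 | 3-(1,3-dioxolan-2-yl)-2,4-difluoro-6-(methoxymethoxy)benzaldehyde (forms in the flask in step 3) | COCOc1cc(F)c(C2OCCO2)c(F)c1C=O | intermediate
5 | [3-(1,3-dioxolan-2-yl)-2,4-difluoro-6-(methoxymethoxy)phenyl]methanol | COCOc1cc(F)c(C2OCCO2)c(F)c1CO | intermediate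
6 | 2-[3-(chloromethyl)-2,6-difluoro-4-(methoxymethoxy)phenyl]-1,3-dioxolane | COCOc1cc(F)c(C2OCCO2)c(F)c1CCl | intermediate
7 | 2,2-dimethyloxirane | CC1(C)CO1 | starting material
8 | {[3-(1,3-dioxolan-2-yl)-2,4-difluoro-6-(methoxymethoxy)phenyl]methyl}magnesium chloride (forms in the flask in step 5) | COCOc1cc(F)c(C2OCCO2)c(F)c1C[Mg]Cl | intermediate
9 | chloromagnesium 4-[3-(1,3-dioxolan-2-yl)-2,4-difluoro-6-(methoxymethoxy)phenyl]-2-methylbutan-2-olate (forms in the flask in step 5) | COCOc1cc(F)c(C2OCCO2)c(F)c1CCC(C)(C)O[Mg]Cl | intermediate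
10 | 2-[7-fluoro-5-(methoxymethoxy)-2,2-dimethyl-3,4-dihydro-2H-chromen-8-yl]-1,3-dioxolane | COCOc1cc(F)c(C2OCCO2)c2OC(C)(C)CCc12 | intermediate
11 | 2-[7-fluoro-5-(methoxymethoxy)-2,2-dimethyl-6-(3-methylbut-2-en-1-yl)-3,4-dihydro-2H-chromen-8-yl]-1,3-dioxolane | COCOc1c(CC=C(C)C)c(F)c(C2OCCO2)c2OC(C)(C)CCc12 | intermediate
12 | 7-fluoro-5-(methoxymethoxy)-2,2-dimethyl-6-(3-methylbut-2-en-1-yl)-3,4-dihydro-2H-chromene-8-carbaldehyde | COCOc1c(CC=C(C)C)c(F)c(C=O)c2OC(C)(C)CCc12 | intermediate
13 | 7-fluoro-5-(methoxymethoxy)-2,2-dimethyl-6-(3-methylbut-2-en-1-yl)-3,4-dihydro-2H-chromene-8-carboxylic acid | COCOc1c(CC=C(C)C)c(F)c(C(=O)O)c2OC(C)(C)CCc12 | intermediate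
14 | 2,5-dihydroxybenzaldehyde | O=Cc1cc(O)ccc1O | starting material
15 | 2,5-bis(methoxymethoxy)benzaldehyde | COCOc1ccc(OCOC)c(C=O)c1 | intermediate
16 | 4-bromo-2,5-bis(methoxymethoxy)benzaldehyde | O=Cc1cc(OCOC)c(Br)cc1OCOC | intermediate
17 | 4-bromo-2,5-bis(methoxymethoxy)phenyl formate (forms in the flask in step 11) | O=COc1cc(OCOC)c(Br)cc1OCOC | intermediate
18 | 4-bromo-2,5-bis(methoxymethoxy)phenol | Oc1cc(OCOC)c(Br)cc1OCOC | intermediate
19 | 1-bromo-2,5-bis(methoxymethoxy)-4-[(2-methylbut-3-yn-2-yl)oxy]benzene | C#CC(C)(C)Oc1cc(OCOC)c(Br)cc1OCOC | intermediate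
20 | 6-bromo-5,8-bis(methoxymethoxy)-2,2-dimethyl-2H-chromene | COCOc1cc(Br)c(OCOC)c2C=CC(C)(C)Oc12 | intermediate
21 | ethyl 2-[5,8-bis(methoxymethoxy)-2,2-dimethyl-2H-chromen-6-yl]acetate | CCOC(=O)Cc1cc(OCOC)c2OC(C)(C)C=Cc2c1OCOC | intermediate
22 | 7-fluoro-5-(methoxymethoxy)-2,2-dimethyl-6-(3-methylbut-2-en-1-yl)-3,4-dihydro-2H-chromene-8-carbonyl chloride (forms in the flask in step 15) | COCOc1c(CC=C(C)C)c(F)c(C(Cl)=O)c2OC(C)(C)CCc12 | intermediate
23 | ethyl 2-[5,8-bis(methoxymethoxy)-2,2-dimethyl-2H-chromen-6-yl]-3-[7-fluoro-5-(methoxymethoxy)-2,2-dimethyl-6-(3-methylbut-2-en-1-yl)-3,4-dihydro-2H-chromen-8-yl]-3-oxopropanoate (racemic, enolizable) | CCOC(=O)C(C(=O)c1c(F)c(CC=C(C)C)c(OCOC)c2CCC(C)(C)Oc12)c1cc(OCOC)c2OC(C)(C)C=Cc2c1OCOC | intermediate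
24 | 2-ethoxy-7-(methoxymethoxy)-8-(3-methylbut-2-en-1-yl)-3-[5,8-bis(methoxymethoxy)-2,2-dimethyl-2H-chromen-6-yl]-4H-chromen-4-one with a 2,2-dimethyl-3,4-dihydro-2H-pyran fused at C5–C6 (ring oxygen on C5) | CCOc1oc2c(CC=C(C)C)c(OCOC)c3c(c2c(=O)c1-c1cc(OCOC)c2OC(C)(C)C=Cc2c1OCOC)OC(C)(C)CC3 | intermediate
25 | CNP0081330.0: 7,5'-dihydroxy-8-prenyl-coumaronochromone with a 2,2-dimethyl-3,4-dihydro-2H-pyran fused at C5–C6 (oxygen on C5) and a 2,2-dimethyl-2H-pyran fused at C3'–C4' (oxygen on C4') | CC(C)=CCc1c(O)c2c(c3c(=O)c4c(oc13)oc1c3c(c(O)cc14)OC(C)(C)C=C3)OC(C)(C)CC2 | target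

**Step count and risks**

Total steps: 17. Longest linear sequence: 11 (steps 1–8, then 15–17); the ring B branch (steps 9–14) joins at step 15.

Steps most likely to fail:

- Step 5. The benzylic halide may homocouple during magnesium insertion. Magnesium halide may isomerize the oxirane to isobutyraldehyde before the copper-catalysed opening. The ring closure on a fluoroarene without a strong activating group may be slow and stop at the open-chain alcohol. The fallback builds the same ring by olefination and separate ring closure. It sets out from 4, which is isolated when step 3 is stopped before the borohydride stage. Wittig olefination with 1-(triphenylphosphoranylidene)propan-2-one (toluene, 80 °C) should give the (E)-enone F1. Hydrogenation over palladium on carbon (H2, Pd/C, EtOAc) should give the saturated ketone F2. MeMgBr (THF, 0 °C) should give the tertiary alcohol F3. NaH in DMF at 100 °C then closes the ring by SNAr, and the route is rejoined at 10.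

- Step 15. The enolate may be acylated on oxygen, or the two doubly ortho-substituted partners may combine too slowly, so that the acid chloride is hydrolysed on work-up. The fallback replaces the acylation by aldol addition and oxidation. It sets out from aldehyde 12 and ester 21. The lithium enolate of 21 (LiN(i-Pr)2, THF, −78 °C) should add to 12 to give the β-hydroxy ester F4 as a mixture of diastereomers that converge. Dess–Martin oxidation (CH2Cl2, NaHCO3) then returns to 23.

- Step 17. The freed 7-OH may add to the prenyl double bond under acid, the chromene may be damaged during cleavage of three MOM ethers, or the furan closure may stay incomplete. The fallback separates deprotection from ring closure and avoids protic acid. It sets out from 24. ZnBr2 and propane-1-thiol (CH2Cl2, 0 °C → rt) should cleave the MOM ethers to give the triol F5. K2CO3 in DMF (50 °C) should then close the furan ring through the 2'-phenoxide, returning at 25.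

**Further compounds**

F1 | step 5 | (E)-4-[3-(1,3-dioxolan-2-yl)-2,4-difluoro-6-(methoxymethoxy)phenyl]but-3-en-2-one | COCOc1cc(F)c(C2OCCO2)c(F)c1/C=C/C(C)=O
F2 | step 5 | 4-[3-(1,3-dioxolan-2-yl)-2,4-difluoro-6-(methoxymethoxy)phenyl]butan-2-one | COCOc1cc(F)c(C2OCCO2)c(F)c1CCC(C)=O
F3 | step 5 | 4-[3-(1,3-dioxolan-2-yl)-2,4-difluoro-6-(methoxymethoxy)phenyl]-2-methylbutan-2-ol | COCOc1cc(F)c(C2OCCO2)c(F)c1CCC(C)(C)O
F4 | step 15 | ethyl 2-[5,8-bis(methoxymethoxy)-2,2-dimethyl-2H-chromen-6-yl]-3-[7-fluoro-5-(methoxymethoxy)-2,2-dimethyl-6-(3-methylbut-2-en-1-yl)-3,4-dihydro-2H-chromen-8-yl]-3-hydroxypropanoate (mixture of diastereomers) | CCOC(=O)C(C(O)c1c(F)c(CC=C(C)C)c(OCOC)c2CCC(C)(C)Oc12)c1cc(OCOC)c2OC(C)(C)C=Cc2c1OCOC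
F5 | step 17 | 3-(5,8-dihydroxy-2,2-dimethyl-2H-chromen-6-yl)-2-ethoxy-7-hydroxy-8-(3-methylbut-2-en-1-yl)-4H-chromen-4-one with a 2,2-dimethyl-3,4-dihydro-2H-pyran fused at C5–C6 (ring oxygen on C5) | CCOc1oc2c(CC=C(C)C)c(O)c3c(c2c(=O)c1-c1cc(O)c2OC(C)(C)C=Cc2c1O)OC(C)(C)CC3
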